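The route rests on one disconnection, the C9–C10 bond of ring B. These neighbouring halogen-bearing carbons (tertiary C9–Br, secondary C10–Cl) both descend from carbonyl carbons at the ends of the two arms on spiro carbon C6, so a single SmI2 pinacol coupling forms C9–C10, closes ring B and sets the cis-9,10-diol relative to C6. Its precursor is keto aldehyde 12, a 2,6,6-trimethylcyclohexene carrying a 3-oxobutyl and a 2-oxoethyl arm on the (S)-configured quaternary C6, made by catalytic asymmetric enone reduction and Claisen chirality transfer. The diol becomes the trans halide pair by inversion at C10 and retention at C9; ring A is oxidised, brominated and reduced last.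

Key step: step 6

Remark: locants are those of spiro[5.5]undecane (ring A = C1–C5, spiro C6, ring B = C7–C11); all CIP descriptors refer to them.
Remark: 3-ethoxy-2-methylcyclohex-2-en-1-one (1) is taken as a purchasable vinylogous ester.
Remark: stereochemical arguments after step 6 assume the ring B chair that keeps the quaternary C5 equatorial and C1 axial.

Step 1
Reactants: 1 3-ethoxy-2-methylcyclohex-2-en-1-one
Product: 3 3-ethoxy-2,6,6-trimethylcyclohex-2-en-1-one, via monomethylated enone 2 (not isolated)
Conditions: LiN(iPr)2 (1.1 equiv), THF, −78 °C; MeI, −78 to 0 °C; then LiN(iPr)2 (1.2 equiv), −78 °C; MeI, −78 °C to rt (one flask)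
Reagents that add atoms: iodomethane, CI
Why: Kinetic deprotonation of a vinylogous ester occurs at the alpha-prime carbon and each lithium enolate is C-methylated (Stork–Danheiser alkylation), so the gem-dimethyl group is placed regiospecifically next to the ketone.

Step 2
Reactants: 3 3-ethoxy-2,6,6-trimethylcyclohex-2-en-1-one; 4 2-(2-bromoethyl)-2-methyl-1,3-dioxolane
Product: 7 2,4,4-trimethyl-3-[2-(2-methyl-1,3-dioxolan-2-yl)ethyl]cyclohex-2-en-1-one, via Grignard reagent 5 (not isolated), via tertiary carbinol adduct 6 (not isolated)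
Conditions: 4, Mg turnings, THF, 25–30 °C; anhydrous CeCl3, THF, −78 °C; 3, −78 to 0 °C; sat. aq. NH4Cl; then 0.1 M HCl, THF, 0 °C, brief
Reagents that add atoms: water, O (carbonyl oxygen of 7); magnesium, [Mg] (metal of 5 only)
Why: CeCl3-assisted 1,2-addition of the Grignard reagent to the hindered ketone, which has no alpha hydrogen, followed by acid-triggered allylic transposition of the beta-hydroxy enol ether (Stork–Danheiser transposition) should give the transposed enone, the cold dilute acid being too mild to open the dioxolane.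

Step 3
Reactants: 7 2,4,4-trimethyl-3-[2-(2-methyl-1,3-dioxolan-2-yl)ethyl]cyclohex-2-en-1-one
Product: 8 (R)-2,4,4-trimethyl-3-[2-(2-methyl-1,3-dioxolan-2-yl)ethyl]cyclohex-2-en-1-ol
Conditions: (S)-2-methyl-CBS-oxazaborolidine (0.2 equiv), BH3·SMe2, THF, −30 °C; MeOH quench
Reagents that add atoms: none
Why: Corey–Bakshi–Shibata reduction, in which the oxazaborolidine–borane complex binds the ketone away from the larger alpha-methylated alkenyl side and delivers hydride to one face, so the (S)-catalyst should give the (R)-carbinol.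

Step 4
Reactants: 8 (R)-2,4,4-trimethyl-3-[2-(2-methyl-1,3-dioxolan-2-yl)ethyl]cyclohex-2-en-1-ol; 9 ethyl vinyl ether
Product: 11 (S)-2-{2,6,6-trimethyl-1-[2-(2-methyl-1,3-dioxolan-2-yl)ethyl]cyclohex-2-en-1-yl}acetaldehyde, via allyl vinyl ether 10 (not isolated)
Conditions: 9 (solvent), Hg(OAc)2 (cat.), reflux; evaporate; toluene, Et3N (trace), 180 °C, sealed tube
Reagents that add atoms: none
Why: Mercury-catalysed transvinylation followed by thermal Claisen rearrangement forms the C6–C11 bond suprafacially through a cyclic six-membered transition state on the face that carried the oxygen, so the (R)-carbinol is transferred to the (S)-quaternary C6 while the alkene moves to C1=C2.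

Step 5
Reactants: 11 (S)-2-{2,6,6-trimethyl-1-[2-(2-methyl-1,3-dioxolan-2-yl)ethyl]cyclohex-2-en-1-yl}acetaldehyde
Product: 12 (S)-2-[2,6,6-trimethyl-1-(3-oxobutyl)cyclohex-2-en-1-yl]acetaldehyde
Conditions: AcOH/THF/H2O (3:1:1), 40 °C
Reagents that add atoms: water, O
Why: Acid-catalysed ketal hydrolysis frees the methyl ketone under conditions mild enough to spare the aldehyde and the trisubstituted alkene, and no stereocentre is touched.

Step 6
Reactants: 12 (S)-2-[2,6,6-trimethyl-1-(3-oxobutyl)cyclohex-2-en-1-yl]acetaldehyde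
Product: 13 (6S,9S,10R)-1,5,5,9-tetramethylspiro[5.5]undec-1-ene-9,10-diol
Conditions: SmI2 (2.5 equiv), t-BuOH (2 equiv), THF, −78 °C to rt, 12 added slowly at high dilution; aq. NH4Cl
Reagents that add atoms: none
Why: Divalent samarium transfers an electron to the more easily reduced aldehyde, the C10 ketyl adds to the samarium-coordinated C9 ketone carbon, and a second electron transfer gives a samarium diolate that is protonated on work-up. The closest known reaction type is the SmI2-mediated intramolecular pinacol coupling of keto aldehydes to cis-cycloalkane-1,2-diols. Ring B closes in a 6-exo-trig mode, the ketyl carbon attacking the carbonyl carbon with the C=O bond outside the forming ring. C9 and C10 should be set cis by the trivalent samarium that bridges both oxygens, and their placement relative to C6 by a chair-like transition state with the bulkier quaternary C5 and the ketone methyl equatorial, which puts both oxygens on the C5 side (9S,10R). The step needs reduction of the aldehyde before the ketone, ring closure ahead of intermolecular coupling and an untouched alkene: the aldehyde is the better electron acceptor, the quaternary C6 holds the two arms together, and an isolated trisubstituted alkene is not reduced by SmI2 without strongly donating additives.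

Step 7
Reactants: 13 (6S,9S,10R)-1,5,5,9-tetramethylspiro[5.5]undec-1-ene-9,10-diol
Product: 14 (6S,9S,10R)-9,10-(isopropylidenedioxy)-1,5,5,9-tetramethylspiro[5.5]undec-1-ene
Conditions: 2,2-dimethoxypropane, PPTS (cat.), CH2Cl2, rt
Reagents that add atoms: 2,2-dimethoxypropane, COC(C)(C)OC
Why: Acid-catalysed transacetalisation of a cis-1,2-diol (acetonide formation) masks both hydroxyls, including the oxidisable C10 carbinol, without touching a stereocentre.

Step 8
Reactants: 14 (6S,9S,10R)-9,10-(isopropylidenedioxy)-1,5,5,9-tetramethylspiro[5.5]undec-1-ene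
Product: 15 (6S,9S,10R)-9,10-(isopropylidenedioxy)-1,5,5,9-tetramethylspiro[5.5]undec-1-en-3-one
Conditions: CrO3, 3,5-dimethylpyrazole, CH2Cl2, −20 °C
Reagents that add atoms: chromium trioxide, O=[Cr](=O)=O
Why: Allylic C–H oxidation with the CrO3–3,5-dimethylpyrazole complex should convert the only ring allylic methylene, C3, into the conjugated ketone, since the other allylic ring carbon C6 is quaternary and C1 carries no hydrogen.

Step 9
Reactants: 15 (6S,9S,10R)-9,10-(isopropylidenedioxy)-1,5,5,9-tetramethylspiro[5.5]undec-1-en-3-one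
Product: 16 (6S,9S,10R)-9,10-dihydroxy-1,5,5,9-tetramethylspiro[5.5]undec-1-en-3-one
Conditions: 80% aq. AcOH, 50 °C
Reagents that add atoms: none
Why: Acid-catalysed acetal hydrolysis returns the cis-diol, and the beta,beta-disubstituted enone is stable to dilute acid.

Step 10
Reactants: 16 (6S,9S,10R)-9,10-dihydroxy-1,5,5,9-tetramethylspiro[5.5]undec-1-en-3-one
Product: 18 9,10-cyclic sulfate of 16, via cyclic sulfite 17 (not isolated)
Conditions: SOCl2, Et3N, CH2Cl2, 0 °C; then RuCl3 (cat.), NaIO4, MeCN/H2O, 0 °C
Reagents that add atoms: thionyl chloride, O=S(Cl)Cl; sodium periodate, [Na+].[O-]I(=O)(=O)=O (fourth oxygen on sulfur, delivered through RuO4)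
Why: Sharpless cyclic sulfate synthesis (cyclic sulfite formation, then ruthenium-catalysed oxidation at sulfur) activates both C–O bonds with retention, and the electron-poor enone alkene is a poor substrate for the brief RuO4 exposure.

Step 11
Reactants: 18 9,10-cyclic sulfate of 16
Product: 20 (6S,9S,10S)-10-chloro-9-hydroxy-1,5,5,9-tetramethylspiro[5.5]undec-1-en-3-one, via lithium chloro sulfate 19 (not isolated)
Conditions: LiCl, DMF, 60 °C; then H2SO4 (cat.), H2O, THF, rt
Reagents that add atoms: lithium chloride, [Li+].[Cl-]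
Why: SN2 opening of the cyclic sulfate by chloride at the secondary C10 (epoxide-like trans-diaxial opening; the tertiary C9–O bond cannot undergo SN2) inverts C10, and acid hydrolysis of the sulfate monoester at the S–O bond returns the C9 alcohol with retention.

Step 12
Reactants: 20 (6S,9S,10S)-10-chloro-9-hydroxy-1,5,5,9-tetramethylspiro[5.5]undec-1-en-3-one
Product: 21 (6S,9S,10S)-9-bromo-10-chloro-1,5,5,9-tetramethylspiro[5.5]undec-1-en-3-one
Conditions: HBr (33% in AcOH), LiBr, CH2Cl2, 0 °C to rt
Reagents that add atoms: hydrogen bromide, Br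
Why: SN1-type substitution of the tertiary alcohol in which the anti-periplanar C10 chlorine assists ionisation and shields its own face (neighbouring-group participation through a chloronium-like cation), so bromide should enter the tertiary C9 (Markovnikov opening) from the face the hydroxyl left, giving the trans bromide–chloride with overall retention, while any alkene from proton loss re-adds HBr to the same cation.

Step 13
Reactants: 21 (6S,9S,10S)-9-bromo-10-chloro-1,5,5,9-tetramethylspiro[5.5]undec-1-en-3-one
Product: 23 (4R,6R,9S,10S)-4,9-dibromo-10-chloro-1,5,5,9-tetramethylspiro[5.5]undec-1-en-3-one, via silyl dienol ether 22 (not isolated)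
Conditions: LiN(SiMe3)2, Me3SiCl, THF, −78 °C; then N-bromosuccinimide, THF, −78 to 0 °C
Reagents that add atoms: N-bromosuccinimide, O=C1CCC(=O)N1Br; chlorotrimethylsilane, C[Si](C)(C)Cl (silyl group of 22 only)
Why: Kinetic alpha-prime enolisation of the isophorone-type enone, trapping as the cross-conjugated silyl dienol ether and electrophilic bromination place bromine at C4, and it is expected to enter anti to the pseudoaxial C5 methyl in the ring A conformer that turns the C1 methyl away from the axial C10 chlorine, which is the face bearing C11 and gives the (4R) epimer.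

Step 14
Reactants: 23 (4R,6R,9S,10S)-4,9-dibromo-10-chloro-1,5,5,9-tetramethylspiro[5.5]undec-1-en-3-one
Product: 24 (3S,4R,6R,9S,10S)-4,9-dibromo-10-chloro-1,5,5,9-tetramethylspiro[5.5]undec-1-en-3-ol
Conditions: NaBH4, CeCl3·7H2O, MeOH, −78 °C
Reagents that add atoms: none
Why: Luche 1,2-reduction of the alpha-bromo enone, in which hydride should add to C3 anti to the pseudoaxial C4–Br bond (polar Felkin–Anh control, as in the reduction of 2-bromocyclohexanones to cis-bromohydrins), sets the (3S) carbinol cis to bromine while the alkyl halides are inert.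

Compound list
1 | 3-ethoxy-2-methylcyclohex-2-en-1-one | CCOC1=C(C)C(=O)CCC1 | starting material
2 | 3-ethoxy-2,6-dimethylcyclohex-2-en-1-one (racemic) | CCOC1=C(C)C(=O)C(C)CC1 | intermediate
3 | 3-ethoxy-2,6,6-trimethylcyclohex-2-en-1-one | CCOC1=C(C)C(=O)C(C)(C)CC1 | intermediate
4 | 2-(2-bromoethyl)-2-methyl-1,3-dioxolane | CC1(CCBr)OCCO1 | starting material
5 | [2-(2-methyl-1,3-dioxolan-2-yl)ethyl]magnesium bromide | CC1(CC[Mg]Br)OCCO1 | intermediate
6 | 3-ethoxy-2,6,6-trimethyl-1-[2-(2-methyl-1,3-dioxolan-2-yl)ethyl]cyclohex-2-en-1-ol (racemic) | CCOC1=C(C)C(O)(CCC2(C)OCCO2)C(C)(C)CC1 | intermediate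
7 | 2,4,4-trimethyl-3-[2-(2-methyl-1,3-dioxolan-2-yl)ethyl]cyclohex-2-en-1-one | CC1=C(CCC2(C)OCCO2)C(C)(C)CCC1=O | intermediate
8 | (R)-2,4,4-trimethyl-3-[2-(2-methyl-1,3-dioxolan-2-yl)ethyl]cyclohex-2-en-1-ol | O[C@@H]1CCC(C)(C)C(CCC2(C)OCCO2)=C1C | intermediate
9 | ethyl vinyl ether | C=COCC | starting material
10 | vinyl ether of 8, (R)-2-methyl-2-[2-(2,6,6-trimethyl-3-vinyloxycyclohex-1-en-1-yl)ethyl]-1,3-dioxolane | C=CO[C@@H]1CCC(C)(C)C(CCC2(C)OCCO2)=C1C | intermediate
11 | (S)-2-{2,6,6-trimethyl-1-[2-(2-methyl-1,3-dioxolan-2-yl)ethyl]cyclohex-2-en-1-yl}acetaldehyde | CC1=CCCC(C)(C)[C@@]1(CC=O)CCC2(C)OCCO2 | intermediate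
12 | (S)-2-[2,6,6-trimethyl-1-(3-oxobutyl)cyclohex-2-en-1-yl]acetaldehyde | CC1=CCCC(C)(C)[C@@]1(CC=O)CCC(C)=O | intermediate
13 | (6S,9S,10R)-1,5,5,9-tetramethylspiro[5.5]undec-1-ene-9,10-diol (cis-diol, both hydroxyls on the C5 side of ring B) | CC1=CCCC(C)(C)[C@@]12CC[C@](C)(O)[C@H](O)C2 | intermediate
14 | (6S,9S,10R)-9,10-(isopropylidenedioxy)-1,5,5,9-tetramethylspiro[5.5]undec-1-ene | CC1=CCCC(C)(C)[C@@]12CC[C@](C)(OC(C)(C)O3)[C@H]3C2 | intermediate
15 | (6S,9S,10R)-9,10-(isopropylidenedioxy)-1,5,5,9-tetramethylspiro[5.5]undec-1-en-3-one | CC1=CC(=O)CC(C)(C)[C@@]12CC[C@](C)(OC(C)(C)O3)[C@H]3C2 | intermediate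
16 | (6S,9S,10R)-9,10-dihydroxy-1,5,5,9-tetramethylspiro[5.5]undec-1-en-3-one | CC1=CC(=O)CC(C)(C)[C@@]12CC[C@](C)(O)[C@H](O)C2 | intermediate
17 | 9,10-cyclic sulfite of 16 (mixture at sulfur) | CC1=CC(=O)CC(C)(C)[C@@]12CC[C@](C)(OS(=O)O3)[C@H]3C2 | intermediate
18 | 9,10-cyclic sulfate of 16 | CC1=CC(=O)CC(C)(C)[C@@]12CC[C@](C)(OS(=O)(=O)O3)[C@H]3C2 | intermediate
19 | lithium (6S,9S,10S)-10-chloro-1,5,5,9-tetramethyl-3-oxospiro[5.5]undec-1-en-9-yl sulfate | CC1=CC(=O)CC(C)(C)[C@@]12CC[C@](C)(OS(=O)(=O)[O-])[C@@H](Cl)C2.[Li+] | intermediate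
20 | (6S,9S,10S)-10-chloro-9-hydroxy-1,5,5,9-tetramethylspiro[5.5]undec-1-en-3-one | CC1=CC(=O)CC(C)(C)[C@@]12CC[C@](C)(O)[C@@H](Cl)C2 | intermediate
21 | (6S,9S,10S)-9-bromo-10-chloro-1,5,5,9-tetramethylspiro[5.5]undec-1-en-3-one | CC1=CC(=O)CC(C)(C)[C@@]12CC[C@](C)(Br)[C@@H](Cl)C2 | intermediate
22 | (6R,9S,10S)-9-bromo-10-chloro-1,5,5,9-tetramethyl-3-(trimethylsilyloxy)spiro[5.5]undeca-1,3-diene | CC1=CC(O[Si](C)(C)C)=CC(C)(C)[C@@]12CC[C@](C)(Br)[C@@H](Cl)C2 | intermediate
23 | (4R,6R,9S,10S)-4,9-dibromo-10-chloro-1,5,5,9-tetramethylspiro[5.5]undec-1-en-3-one | CC1=CC(=O)[C@H](Br)C(C)(C)[C@@]12CC[C@](C)(Br)[C@@H](Cl)C2 | intermediate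
24 | (3S,4R,6R,9S,10S)-4,9-dibromo-10-chloro-1,5,5,9-tetramethylspiro[5.5]undec-1-en-3-ol | CC1=C[C@H](O)[C@H](Br)C(C)(C)[C@@]12CC[C@](C)(Br)[C@@H](Cl)C2 | target

Total step count: 14. Longest linear sequence: 14 steps (1 to 24); 4 and 9 enter without separate steps.

Steps most likely to fail

Step 6. The two chair-like coupling modes may be poorly discriminated, so that the cis-diol forms on the C1 side of ring B, or some trans-diol forms. Intermolecular coupling or aldol condensation under the Lewis acidic samarium alkoxides may also compete. The fallback sets out from 12: a McMurry coupling with low-valent titanium (TiCl4, Zn dust, pyridine, THF, reflux, slow addition) closes the same C9–C10 bond as an alkene, giving (S)-1,5,5,9-tetramethylspiro[5.5]undeca-1,9-diene F1. Dihydroxylation with OsO4 (cat.) and N-methylmorpholine N-oxide in acetone/H2O at 0 °C should then take the less hindered ring B alkene, because the ring A alkene is flanked by the quaternary C6. Attack from the face anti to the axial C1 comes back to the route at 13.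

Step 12. Proton loss from the C9 cation may outrun bromide capture, or an unbridged cation may be attacked from the chlorine face, eroding retention at C9. The fallback sets out from 20: dehydration with POCl3 in pyridine (anti elimination through the axial C8 hydrogen) gives (6S,10S)-10-chloro-1,5,5,9-tetramethylspiro[5.5]undeca-1,8-dien-3-one F2. Markovnikov hydrobromination with anhydrous HBr in CH2Cl2 at −40 °C then protonates C8 and generates the same beta-chloro C9 cation at low temperature. Bromide adds anti to chlorine, and the fallback comes back to the route at 21.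

Step 13. Facial bias at C4 may be insufficient if ring B does not hold the chair with an axial C10 chlorine, so that bromine also enters on the face of C7. The fallback sets out from 21: the bromination mixture is separated and the unwanted (4S,6R,9S,10S)-4,9-dibromo-10-chloro-1,5,5,9-tetramethylspiro[5.5]undec-1-en-3-one F3 is equilibrated at C4 by acid-catalysed enolisation (HBr cat., AcOH, rt). Thermodynamic control thus replaces kinetic face selection, and C4 is the only centre able to epimerise. The mixture is separated again and the fallback comes back to the route at 23.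

Further compounds
F1 | step 6 | (S)-1,5,5,9-tetramethylspiro[5.5]undeca-1,9-diene | CC1=CCCC(C)(C)[C@@]12CCC(C)=CC2
F2 | step 12 | (6S,10S)-10-chloro-1,5,5,9-tetramethylspiro[5.5]undeca-1,8-dien-3-one | CC1=CC(=O)CC(C)(C)[C@@]12CC=C(C)[C@@H](Cl)C2
F3 | step 13 | (4S,6R,9S,10S)-4,9-dibromo-10-chloro-1,5,5,9-tetramethylspiro[5.5]undec-1-en-3-one | CC1=CC(=O)[C@@H](Br)C(C)(C)[C@@]12CC[C@](C)(Br)[C@@H](Cl)C2
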